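## Retrosynthetic overview

1. The last C–C bond (C6–prenyl on the benzofuran) comes from an aromatic Claisen rearrangement of the 7‑O‑(1,1‑dimethylallyl) ether of the hydroxybenzofuran; the pivalate is then removed in the same flask.
2. The free benzofuran‑7‑ol comes from its methyl ether; the furan ring comes from ozonolysis and cyclodehydration of an ortho‑prenyl phenol.
3. That ortho‑prenyl phenol comes from a first aromatic Claisen rearrangement of a 4'‑O‑(1,1‑dimethylallyl) ether, sent to C5' because C3' carries the natural OMe.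
4. The C2 stereocentre, rings A and C, and the differentiated 3',4'‑dioxygenation are bought in (2S)‑homoeriodictyol; the 7‑OH is masked as a pivalate.
5. Ring order: rings A, C and the benzene ring B are present from the start; the furan is closed in step 5; the prenyl C–C bond is made in step 8.

Assumption: (2S)‑homoeriodictyol is bought as the natural enantiomer and its ee is confirmed by chiral HPLC before use.

## Route

Step 1
Reactants: 1 2‑methylbut‑3‑en‑2‑ol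
Product: 2 tert‑butyl 2‑methylbut‑3‑en‑2‑yl carbonate
Conditions: n‑BuLi, THF, −78 → 0 °C; Boc2O, 0 °C → rt; H2O
Reagents that add atoms: di‑tert‑butyl dicarbonate CC(C)(C)OC(=O)OC(=O)OC(C)(C)C
Why: The lithium alkoxide of the tertiary allylic alcohol is acylated by Boc2O (alkoxide O‑acylation), the standard way to make tertiary allylic tert‑butyl carbonates.

Step 2
Reactants: 3 (2S)‑5,7‑dihydroxy‑2‑(4‑hydroxy‑3‑methoxyphenyl)chroman‑4‑one ((2S)‑homoeriodictyol)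
Product: 4 (2S)‑5‑hydroxy‑2‑(4‑hydroxy‑3‑methoxyphenyl)‑4‑oxochroman‑7‑yl pivalate
Conditions: PivCl (1.0 equiv), Et3N (1.05 equiv), THF, −40 → 0 °C
Reagents that add atoms: pivaloyl chloride CC(C)(C)C(Cl)=O
Why: Kinetic regioselective O‑acylation, because the 7‑OH is the most acidic and least hindered phenol (the only one turned into its ammonium phenoxide by one equivalent of Et3N), the 4'‑OH is a hindered guaiacol OH and the 5‑OH is chelated to C4=O; the cold, weakly basic medium leaves C2 untouched.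

Step 3
Reactants: 4 (2S)‑5‑hydroxy‑2‑(4‑hydroxy‑3‑methoxyphenyl)‑4‑oxochroman‑7‑yl pivalate; 2 tert‑butyl 2‑methylbut‑3‑en‑2‑yl carbonate
Product: 5 (2S)‑5‑hydroxy‑2‑[3‑methoxy‑4‑(2‑methylbut‑3‑en‑2‑yloxy)phenyl]‑4‑oxochroman‑7‑yl pivalate
Conditions: Pd(PPh3)4 (5 mol %), 2 (1.3 equiv), THF, 0 °C, 2 h
Reagents that add atoms: none
Why: Decarboxylative Tsuji–Trost O‑allylation in which the 4'‑phenoxide attacks the tertiary terminus of the 1,1‑dimethylallyl complex of palladium under kinetic control at 0 °C, giving the branched ether at the only non‑chelated OH without added base.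

Step 4
Reactants: 5 (2S)‑5‑hydroxy‑2‑[3‑methoxy‑4‑(2‑methylbut‑3‑en‑2‑yloxy)phenyl]‑4‑oxochroman‑7‑yl pivalate
Product: 6 (2S)‑5‑hydroxy‑2‑[4‑hydroxy‑3‑methoxy‑5‑(3‑methylbut‑2‑enyl)phenyl]‑4‑oxochroman‑7‑yl pivalate
Conditions: PhMe (degassed), 110 °C, sealed tube, 3 h
Reagents that add atoms: none
Why: Aromatic Claisen rearrangement ([3,3]‑sigmatropic) of a tertiary allyl aryl ether, which proceeds near 100 °C and can only end at C5' because C3' carries OMe; the neutral, base‑free medium does not open ring C, so C2 stays (S).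

Step 5
Reactants: 6 (2S)‑5‑hydroxy‑2‑[4‑hydroxy‑3‑methoxy‑5‑(3‑methylbut‑2‑enyl)phenyl]‑4‑oxochroman‑7‑yl pivalate
Product: 8 (2S)‑5‑hydroxy‑2‑(7‑methoxy‑1‑benzofuran‑5‑yl)‑4‑oxochroman‑7‑yl pivalate, via lactol 7 (not isolated)
Conditions: O3 (1.05 equiv, titrated solution), CH2Cl2, −78 °C; PPh3, −78 °C → rt; then p‑TsOH·H2O (5 mol %), rt
Reagents that add atoms: none
Why: Ozonolysis (Criegee) cleaves the electron‑rich trisubstituted alkene far faster than any arene, the arylacetaldehyde closes onto the ortho 4'‑OH as a lactol, and acid‑catalysed dehydration aromatises it to the furan.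

Step 6
Reactants: 8 (2S)‑5‑hydroxy‑2‑(7‑methoxy‑1‑benzofuran‑5‑yl)‑4‑oxochroman‑7‑yl pivalate
Product: 9 (2S)‑5‑hydroxy‑2‑(7‑hydroxy‑1‑benzofuran‑5‑yl)‑4‑oxochroman‑7‑yl pivalate
Conditions: BBr3 (4 equiv), CH2Cl2, −78 → −20 °C; then H2O, 0 °C
Reagents that add atoms: none
Why: Lewis‑acid aryl methyl ether cleavage (bromide attacks the methyl of the boron‑complexed OMe) that spares the hindered aryl pivalate and the benzofuran at low temperature; the complexed OMe is electron‑withdrawing and the furan oxygen is a weak donor, so ring B should not assist C2–O1 ionisation and C2 is expected to stay (S).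

Step 7
Reactants: 9 (2S)‑5‑hydroxy‑2‑(7‑hydroxy‑1‑benzofuran‑5‑yl)‑4‑oxochroman‑7‑yl pivalate; 2 tert‑butyl 2‑methylbut‑3‑en‑2‑yl carbonate
Product: 10 (2S)‑5‑hydroxy‑2‑[7‑(2‑methylbut‑3‑en‑2‑yloxy)‑1‑benzofuran‑5‑yl]‑4‑oxochroman‑7‑yl pivalate
Conditions: Pd(PPh3)4 (5 mol %), 2 (1.3 equiv), THF, 0 °C, 2 h
Reagents that add atoms: none
Why: The same kinetic, branched‑selective Tsuji–Trost O‑allylation, now at the benzofuran 7‑OH, the only free non‑chelated phenol because the more acidic chromanone 7‑OH is still a pivalate.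

Step 8
Reactants: 10 (2S)‑5‑hydroxy‑2‑[7‑(2‑methylbut‑3‑en‑2‑yloxy)‑1‑benzofuran‑5‑yl]‑4‑oxochroman‑7‑yl pivalate
Product: 12 (2S)‑5,7‑dihydroxy‑2‑[7‑hydroxy‑6‑(3‑methylbut‑2‑enyl)‑1‑benzofuran‑5‑yl]chroman‑4‑one, via pivalate 11 (not isolated)
Conditions: PhMe (degassed), 110 °C, 3 h; then 0 °C, MeOH, K2CO3 (1.5 equiv), 0 °C → rt, 1 h; AcOH quench
Reagents that add atoms: none
Why: Key aromatic Claisen rearrangement ([3,3]‑sigmatropic) that delivers the prenyl group to C6, the only ortho carbon bearing H (C7a is the ring fusion), followed by mild base‑mediated methanolysis of the activated aryl pivalate; ring B has no free para‑OH, so this brief cold base treatment does not racemise C2.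

## Compound list

1 | 2‑methylbut‑3‑en‑2‑ol | C=CC(C)(C)O | starting material
2 | tert‑butyl 2‑methylbut‑3‑en‑2‑yl carbonate | C=CC(C)(C)OC(=O)OC(C)(C)C | intermediate
3 | (2S)‑5,7‑dihydroxy‑2‑(4‑hydroxy‑3‑methoxyphenyl)chroman‑4‑one ((2S)‑homoeriodictyol) | COc1cc(ccc1O)[C@@H]2CC(=O)c3c(O)cc(O)cc3O2 | starting material
4 | (2S)‑5‑hydroxy‑2‑(4‑hydroxy‑3‑methoxyphenyl)‑4‑oxochroman‑7‑yl pivalate | COc1cc(ccc1O)[C@@H]2CC(=O)c3c(O)cc(OC(=O)C(C)(C)C)cc3O2 | intermediate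
5 | (2S)‑5‑hydroxy‑2‑[3‑methoxy‑4‑(2‑methylbut‑3‑en‑2‑yloxy)phenyl]‑4‑oxochroman‑7‑yl pivalate | COc1cc(ccc1OC(C)(C)C=C)[C@@H]2CC(=O)c3c(O)cc(OC(=O)C(C)(C)C)cc3O2 | intermediate
6 | (2S)‑5‑hydroxy‑2‑[4‑hydroxy‑3‑methoxy‑5‑(3‑methylbut‑2‑enyl)phenyl]‑4‑oxochroman‑7‑yl pivalate | COc1cc(cc(CC=C(C)C)c1O)[C@@H]2CC(=O)c3c(O)cc(OC(=O)C(C)(C)C)cc3O2 | intermediate
7 | (2S)‑5‑hydroxy‑2‑(2‑hydroxy‑7‑methoxy‑2,3‑dihydro‑1‑benzofuran‑5‑yl)‑4‑oxochroman‑7‑yl pivalate (lactol, both epimers at the hemiacetal carbon) | COc1cc(cc2CC(O)Oc12)[C@@H]3CC(=O)c4c(O)cc(OC(=O)C(C)(C)C)cc4O3 | intermediate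
8 | (2S)‑5‑hydroxy‑2‑(7‑methoxy‑1‑benzofuran‑5‑yl)‑4‑oxochroman‑7‑yl pivalate | COc1cc(cc2ccoc12)[C@@H]3CC(=O)c4c(O)cc(OC(=O)C(C)(C)C)cc4O3 | intermediate
9 | (2S)‑5‑hydroxy‑2‑(7‑hydroxy‑1‑benzofuran‑5‑yl)‑4‑oxochroman‑7‑yl pivalate | Oc1cc(cc2ccoc12)[C@@H]3CC(=O)c4c(O)cc(OC(=O)C(C)(C)C)cc4O3 | intermediate
10 | (2S)‑5‑hydroxy‑2‑[7‑(2‑methylbut‑3‑en‑2‑yloxy)‑1‑benzofuran‑5‑yl]‑4‑oxochroman‑7‑yl pivalate | C=CC(C)(C)Oc1cc(cc2ccoc12)[C@@H]3CC(=O)c4c(O)cc(OC(=O)C(C)(C)C)cc4O3 | intermediate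
11 | (2S)‑5‑hydroxy‑2‑[7‑hydroxy‑6‑(3‑methylbut‑2‑enyl)‑1‑benzofuran‑5‑yl]‑4‑oxochroman‑7‑yl pivalate | CC(C)=CCc1c(cc2ccoc2c1O)[C@@H]3CC(=O)c4c(O)cc(OC(=O)C(C)(C)C)cc4O3 | intermediate
12 | (2S)‑5,7‑dihydroxy‑2‑[7‑hydroxy‑6‑(3‑methylbut‑2‑enyl)‑1‑benzofuran‑5‑yl]chroman‑4‑one | CC(C)=CCc1c([C@@H]2CC(=O)c3c(O)cc(O)cc3O2)cc2ccoc2c1O | target

## Step count and risks

Total steps: 8. Longest linear sequence: 7 (compound 3 to compound 12, steps 2–8); step 1 is a side branch that makes the reagent 2.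

**Step 6 (demethylation) is the weakest step.** A boron halide can ionise the benzylic C2–O1 bond of a flavanone or attack the benzofuran, which would erode the ee; the ee of 9 must be checked by chiral HPLC. The fallback sets out from 6 and moves the unmasking ahead of furan formation. There the free 4'‑OH ortho to the OMe allows the pyridine‑buffered, chelation‑directed aluminium method (AlCl3, pyridine, CH2Cl2, 40 °C), which is known to tolerate allyl side chains. This gives the catechol (2S)‑2‑[3,4‑dihydroxy‑5‑(3‑methylbut‑2‑enyl)phenyl]‑5‑hydroxy‑4‑oxochroman‑7‑yl pivalate F3. Ozonolysis with exactly one equivalent of ozone at −78 °C and PPh3 work‑up gives the lactol (2S)‑5‑hydroxy‑2‑(2,7‑dihydroxy‑2,3‑dihydro‑1‑benzofuran‑5‑yl)‑4‑oxochroman‑7‑yl pivalate F4; only the 4'‑OH can reach the aldehyde. Catalytic p‑TsOH then dehydrates F4, and the fallback comes back to the route at 9. This detour carries its own risks (a catechol under ozone, an aluminium phenoxide para to C2).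

**Step 2 (selective 7‑O‑pivaloylation)** may give 4'‑O‑acyl or diacyl material, since acyl groups can end up on the less acidic phenol. The fallback sets out from 3 and avoids any selective acylation. Both acidic phenols are etherified with 2 (2.5 equiv, Pd(PPh3)4, THF, 0 °C, kept cold) to give (2S)‑5‑hydroxy‑2‑[3‑methoxy‑4‑(2‑methylbut‑3‑en‑2‑yloxy)phenyl]‑7‑(2‑methylbut‑3‑en‑2‑yloxy)chroman‑4‑one F1. The 7‑O‑allylic ether, whose phenoxide is by far the better leaving group, is then removed selectively with Pd(PPh3)4 and morpholine (1.0 equiv) in THF at −20 °C. This gives (2S)‑5,7‑dihydroxy‑2‑[3‑methoxy‑4‑(2‑methylbut‑3‑en‑2‑yloxy)phenyl]chroman‑4‑one F2, in which the 7‑OH is the only phenol that can be acylated. PivCl and Et3N at −40 °C then bring the fallback back to the route at 5.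

**Step 8 (Claisen into the flanked C6 position)** may lose the tertiary ether by ionisation back to 9 instead of rearranging. The fallback sets out from 9 and uses an allyl group that cannot ionise. Mitsunobu allylation (allyl alcohol, PPh3, DIAD, THF, 0 °C) gives (2S)‑5‑hydroxy‑4‑oxo‑2‑(7‑prop‑2‑enoxy‑1‑benzofuran‑5‑yl)chroman‑7‑yl pivalate F5. Thermal Claisen rearrangement (PhNEt2, 190 °C, short microwave heating; ring B has no free para‑OH at this stage) gives (2S)‑5‑hydroxy‑2‑(7‑hydroxy‑6‑prop‑2‑enyl‑1‑benzofuran‑5‑yl)‑4‑oxochroman‑7‑yl pivalate F6. Cross‑metathesis with excess 2‑methylbut‑2‑ene using the second‑generation Grubbs catalyst RuCl2(=CHPh)(H2IMes)(PCy3) in CH2Cl2 at 40 °C turns the allyl into the prenyl group, and the fallback comes back to the route at 11, which is methanolysed as in step 8.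

## Further compounds

F1 | step 2 | (2S)‑5‑hydroxy‑2‑[3‑methoxy‑4‑(2‑methylbut‑3‑en‑2‑yloxy)phenyl]‑7‑(2‑methylbut‑3‑en‑2‑yloxy)chroman‑4‑one | COc1cc(ccc1OC(C)(C)C=C)[C@@H]2CC(=O)c3c(O)cc(OC(C)(C)C=C)cc3O2
F2 | step 2 | (2S)‑5,7‑dihydroxy‑2‑[3‑methoxy‑4‑(2‑methylbut‑3‑en‑2‑yloxy)phenyl]chroman‑4‑one | COc1cc(ccc1OC(C)(C)C=C)[C@@H]2CC(=O)c3c(O)cc(O)cc3O2
F3 | step 6 | (2S)‑2‑[3,4‑dihydroxy‑5‑(3‑methylbut‑2‑enyl)phenyl]‑5‑hydroxy‑4‑oxochroman‑7‑yl pivalate | Oc1cc(cc(CC=C(C)C)c1O)[C@@H]2CC(=O)c3c(O)cc(OC(=O)C(C)(C)C)cc3O2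
F4 | step 6 | (2S)‑5‑hydroxy‑2‑(2,7‑dihydroxy‑2,3‑dihydro‑1‑benzofuran‑5‑yl)‑4‑oxochroman‑7‑yl pivalate | Oc1cc(cc2CC(O)Oc12)[C@@H]3CC(=O)c4c(O)cc(OC(=O)C(C)(C)C)cc4O3
F5 | step 8 | (2S)‑5‑hydroxy‑4‑oxo‑2‑(7‑prop‑2‑enoxy‑1‑benzofuran‑5‑yl)chroman‑7‑yl pivalate | C=CCOc1cc(cc2ccoc12)[C@@H]3CC(=O)c4c(O)cc(OC(=O)C(C)(C)C)cc4O3
F6 | step 8 | (2S)‑5‑hydroxy‑2‑(7‑hydroxy‑6‑prop‑2‑enyl‑1‑benzofuran‑5‑yl)‑4‑oxochroman‑7‑yl pivalate | C=CCc1c(cc2ccoc2c1O)[C@@H]3CC(=O)c4c(O)cc(OC(=O)C(C)(C)C)cc4O3
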